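## The problem

The target 23 is a coumarin in which every carbon of the benzene ring (ring A: C4a, C5, C6, C7, C8, C8a) is substituted. C8a carries the lactone oxygen, C6 and C8 carry methyl groups, C7 a free hydroxyl, C4a the C4 methine and C5 a (2R,3S)-3-hydroxybutan-2-yl chain (C1'' benzylic, C2'' carbinol). C3 of the lactone ring carries a (2R)-2-methyl-2,3-dihydro-4H-pyran-4-one bound through C6'. The first task is therefore a hexasubstituted arene with a fixed order of substituents, one of them a branched, stereodefined alkyl group that stepwise substitution of a resorcinol cannot place well. C1'' and C2'' are adjacent, so one can direct the other. C2' lies seven bonds from C1'' across two flat rings, is controlled by neither, and needs its own source. Several groups will not survive rough treatment: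
- the dihydropyranone is a β-alkoxy enone that adds amines at C6' and can open by retro-oxa-Michael loss of O1' from C2', which would erase that centre;
- the coumarin lactone opens with hydroxide, and the resorcinol ring is easily oxidized;
- the C2'' hydroxyl lies within reach of C4 and closes an isochroman ring on any electrophilic carbon there.

What makes a short route possible is the pattern of ring A itself. Oxygen on C7 and C8a, methyl on C6 and C8, and carbon on C4a and C5 is the folding pattern of a C-methylated tetraketide. The C4a–C5 bond can therefore be made by an aldol reaction between the α-methylene of a β-keto ester and the far ketone of a linear 3,5,7-triketo ester whose chain end already carries C1'' and C2''.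

## Retrosynthesis

**23 to 13 and 20.** The first cut opens the lactone ring at C3=C4 and O1–C2, the two bonds of a Knoevenagel condensation followed by lactonization. It gives lactol 13, whose open form is salicylaldehyde 21, and pyranonylacetic ester 20, whose methylene lies between the ester and the vinylogous ketone. Cutting C3–C6' instead would mean a cross-coupling of two functionalized heterocycles, and building the pyranone on a finished coumarin would mean enolate chemistry on a 3-acylcoumarin. The chosen cut joins two finished enantiopure halves in the last step and needs no protecting group. The forward reaction must condense at the ester methylene of 20 under amine catalysis mild enough to spare the β-alkoxy enone and C2', and must end in the coumarin, not in an isochroman. Intermediate 22 has one irreversible exit, closure of the C8a hydroxyl on the ester.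

**20 to 14 and 17.** The O1'–C6' bond of 20 is cut by reversing a cyclodehydration, which leads to δ-hydroxy-β-diketo ester 19 and its silyl ether 18. Cutting the C5–C6 chain bond of 18 gives methyl acetoacetate 17 and Weinreb amide 16, which comes through silyl ether 15 from methyl (3R)-3-hydroxybutanoate 14. This takes C2' from the chiral pool with no doubt about its configuration. The precursors are simple, and the forward steps only have to keep the C7–O bond of the chain intact.

**13 to 10.** Lactol 13 is the half-reduced form of dihydroisocoumarin 12, and 12 is the lactone of hydroxy ester 11, the desilylated form of resorcylate 10. The lactone ties the side-chain hydroxyl and the carboxyl carbon into one stable ring, so the aldehyde oxidation level is reached in one reduction without phenol protection. The neighbouring option, reducing the ester of 10 to a benzylic alcohol and reoxidizing, takes one step more and passes through an electron-rich hydroxybenzyl alcohol prone to quinone methide formation. The forward steps must stop the reduction at the lactol despite two free phenols.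

**10 to 8 (key cut).** Cutting the C4a–C5 bond of the arene unfolds 10 into the linear triketo ester 8 through aldol adduct 9. No other cut of ring A removes the ring and all questions of substituent order at once. The two methyl groups, both oxygens, the carboxyl carbon and the side chain with its two stereocentres are already in sequence along the chain of 8. Compound 8 has no ring and only the two stereocentres of the chain end. The forward reaction must close C2 onto C7 in preference to Claisen closure and O-cyclization, and must leave C8 and the silyloxy group at C9 untouched.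

**8 to 7 and 4.** The C6–C7 bond of 8 is cut to give diketo ester 7 and the chiral Weinreb amide 4. This cut places the only stereodefined piece at the chain terminus, where the terminal carbanion of a polyanion of 7 reacts. It also forms the C7 ketone last, as a chelated adduct that never meets free base. Cuts further inside the chain would need the acylation of an α-chiral ketone enolate and would put C8 at risk. The forward reaction asks for terminal C-acylation of the trianion of 7 without enolization of 4.

**7 and 4 to starting materials.** Diketo ester 7 is cut at C4–C5 into methyl 3-oxopentanoate 5 and N-methoxy-N-methylpropanamide 6, a dianion γ-acylation. Amide 4 comes from ester 3, the silyl ether of anti-hydroxy ester 2, and the C2–methyl bond of 2 is cut by reversing a Fráter–Seebach methylation of ethyl (3S)-3-hydroxybutanoate 1. Here the existing carbinol centre sets the new one, which later becomes C1''.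

## Roads not taken

**Alternative 1:** This cut removes the lactone carbonyl. O1–C2 and C2–C3 are broken, C2 goes back to carbon monoxide A3, and the precursor is styrylphenol A2, an (E)-6-(2-arylvinyl)dihydropyranone with a free C8a hydroxyl, a methoxymethyl ether at C7 and a silyl ether at C2''. In the forward step Pd(OAc)2 A4 (divalent palladium) with an oxidant would bind the phenol, insert A3 and close onto the vinylic C3–H to give coumarin A1.
- Merits: the step is convergent, uses no amine, and brings the pyranone in intact by an olefination. In avoiding the lactol and the isochroman trap it is better than the chosen plan.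
- Weak points: ring A with all six substituents still has to be made by other means. The two phenols must be told apart, which adds a protection and two deprotections after A1. The C–H bond to be carbonylated sits on an electron-poor, cross-conjugated dienone next to a hindered phenol. Oxidizing divalent palladium conditions are applied to an electron-rich, fully substituted phenol.
- Comparison: the chosen plan builds ring A and its substituent order in one fold, needs no phenol protection, and ends in the target without a deprotection step.

**Alternative 2:** This cut breaks C4–C4a and the ester bond O1–C2. The precursor is aryl ester A6, a β-ethoxyacrylate carrying the pyranone on its α-carbon and bound to the C8a oxygen of a pentasubstituted resorcinol. In the forward step acid ionizes the β-ethoxyacrylate, C4a attacks, and loss of the ethoxy group gives coumarin A5. C4a is the only unsubstituted ring carbon and is para to the C7 hydroxyl.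
- Merits: the regiochemistry of the closure cannot go wrong. In this it is as secure as the aldol fold, and the end is equally convergent.
- Weak points: the resorcinol with its stereodefined sec-alkyl group has no simple origin, so the hardest part of the problem is only moved. The esterification must choose between two phenols. The closure needs strong acid in the presence of the dihydropyranone, the silyl ether and a carbinol next to an electron-rich ring. The attack at C4a takes place beside the bulky chain at C5.
- Comparison: the chosen plan makes the arene and places the chain in the same step, and exposes the pyranone only to a weak amine salt.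

**Alternative 3:** This cut opens the pyranone at C2'–C3' and O1'–C6'. The precursor is diene A8, a 1-methoxy-3-silyloxy diene on coumarin C3, together with acetaldehyde A9. In the forward step a chiral tetravalent titanium complex made from Ti(Oi-Pr)4 A10 and an axially chiral diol would join them, and acid would then remove the methoxy group to give coumarin A7.
- Merits: C2' is set by a catalyst at the very end, and the pyranone is never exposed to condensation conditions. In both respects this road is better than the chosen plan.
- Weak points: A9 is volatile, enolizable and a poor partner for this class of catalyst. The stereocentre rests on reagent control alone. A8 can only be made once the complete coumarin, and hence ring A, exists, and its 3-acylcoumarin parentage makes C4 a strong acceptor during enol ether formation. Two silyl ethers must be removed from A7 in the presence of the base-labile pyranone.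
- Comparison: the chosen plan takes C2' from methyl (3R)-3-hydroxybutanoate 14 with a secure configuration and needs no chiral catalyst. It also solves the construction of ring A, which this road leaves open.

Key step: step 6

Remark: compounds 1, 5, 6, 14 and 17 are taken as commercially available. TBS is tert-butyldimethylsilyl. The C4/C6 centres of 7 and 8, the ring centres of 9 and the anomeric carbon of 13 are carried as mixtures because each is erased later.

## Route

Step 1
Reactants: 1 ethyl (3S)-3-hydroxybutanoate
Product: 2 ethyl (2S,3S)-3-hydroxy-2-methylbutanoate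
Conditions: LiN(i-Pr)2 (2.2 equiv), THF, −78 → −20 °C; MeI, DMPU, −78 → 0 °C; aq. NH4Cl
Reagents that add atoms: iodomethane, CI
Why: Fráter–Seebach alkylation: the dilithium alkoxide–enolate of 1 is a six-membered chelate whose C3 methyl shields one face, so iodomethane should enter anti to it and set C2 as S (the later C1''), anti to the existing C3 carbinol.

Step 2
Reactants: 2 ethyl (2S,3S)-3-hydroxy-2-methylbutanoate
Product: 3 ethyl (2S,3S)-3-[(tert-butyldimethylsilyl)oxy]-2-methylbutanoate
Conditions: TBSCl, imidazole, DMF, rt
Reagents that add atoms: tert-butyldimethylsilyl chloride, CC(C)(C)[Si](C)(C)Cl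
Why: Standard imidazole-promoted silylation of a secondary alcohol; the silyl ether prevents hemiketal and pyranone formation at the polyketone stage and brings no acidic proton into the polyanion chemistry.

Step 3
Reactants: 3 ethyl (2S,3S)-3-[(tert-butyldimethylsilyl)oxy]-2-methylbutanoate
Product: 4 (2S,3S)-3-[(tert-butyldimethylsilyl)oxy]-N-methoxy-N,2-dimethylbutanamide
Conditions: MeNH(OMe)·HCl, i-PrMgCl, THF, −20 → 0 °C
Reagents that add atoms: N,O-dimethylhydroxylamine hydrochloride, CNOC.Cl
Why: Weinreb amide formation from an ester with the chloromagnesium amide made in the flask; the reagent acts as a nucleophile and not as a base toward the hindered C2–H, so the α-centre and the β-silyloxy group should persist.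

Step 4
Reactants: 5 methyl 3-oxopentanoate; 6 N-methoxy-N-methylpropanamide
Product: 7 methyl 4-methyl-3,5-dioxoheptanoate
Conditions: LiN(i-Pr)2 (2.1 equiv), THF, −78 → 0 °C; then 6, −78 → 0 °C; aq. NH4Cl
Reagents that add atoms: none
Why: γ-Acylation of a β-keto ester dianion with a Weinreb amide: the second-formed C4 carbanion is the reactive site and the chelated tetrahedral adduct prevents double addition.

Step 5
Reactants: 7 methyl 4-methyl-3,5-dioxoheptanoate; 4 (2S,3S)-3-[(tert-butyldimethylsilyl)oxy]-N-methoxy-N,2-dimethylbutanamide
Product: 8 methyl (8S,9S)-9-[(tert-butyldimethylsilyl)oxy]-4,6,8-trimethyl-3,5,7-trioxodecanoate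
Conditions: 7 (1.5 equiv), LiN(i-Pr)2 (3.1 equiv per 7), THF, −78 → 0 °C; then 4, −78 → −20 °C; aq. NH4Cl–AcOH, 0 °C; used without long storage
Reagents that add atoms: none
Why: Terminal C-acylation of a β,δ-diketo ester trianion (polyanion chemistry), which reacts at its last-formed carbanion C6; the Weinreb adduct stays a chelated tetrahedral intermediate until the mildly acidic quench, so the new C7 ketone never meets base and C8 should not be enolized.

Step 6
Reactants: 8 methyl (8S,9S)-9-[(tert-butyldimethylsilyl)oxy]-4,6,8-trimethyl-3,5,7-trioxodecanoate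
Product: 10 methyl 2,4-dihydroxy-3,5-dimethyl-6-[(2R,3S)-3-[(tert-butyldimethylsilyl)oxy]butan-2-yl]benzoate, via cyclic aldol adduct 9 (not isolated)
Conditions: Cs2CO3 (1.5 equiv), MeOH, 0 °C → rt; then AcOH (excess, buffer), 40 °C
Reagents that add atoms: none
Why: Carbonate in methanol ionizes only the 1,3-dicarbonyl positions of 8, and the enolate of the β-keto ester methylene C2 adds to the C7 ketone in a 6-(enolendo)-exo-trig aldol closure to give 9, which forms the C4a–C5 bond of the target. E1cB loss of water from 9 and enolization of the two remaining ring carbonyls, completed in the caesium acetate/acetic acid buffer, should give the aromatic resorcylate 10 irreversibly. The closest known reaction type is the biomimetic base-mediated cyclization of 3,5,7-triketo esters to resorcylates (polyketide-type aldol aromatization). No stereocentre is formed: the C4 and C6 centres of 8 and the ring centres of 9 vanish on aromatization, and the chain order alone places the methyl groups on C8 and C6, the oxygens on C8a and C7 and the chain end on C5 (coumarin numbering). The step needs C2-to-C7 aldol closure in preference to Claisen closure (C6 onto the ester), O-cyclization to pyranones and retro-Claisen cleavage; C2 is the only unsubstituted and most accessible nucleophilic carbon, the ester is deactivated within an enolized β-keto ester, and a non-chelating carbonate base at or below room temperature is the regime that favours the aldol mode. C8 and the silyloxy group at C9 should be safe because the C8 proton is not flanked by two carbonyls and lies far outside the acidity range of carbonate, so neither epimerization nor β-elimination is expected to compete.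

Step 7
Reactants: 10 methyl 2,4-dihydroxy-3,5-dimethyl-6-[(2R,3S)-3-[(tert-butyldimethylsilyl)oxy]butan-2-yl]benzoate
Product: 12 (3S,4R)-6,8-dihydroxy-3,4,5,7-tetramethyl-3,4-dihydro-1H-isochromen-1-one, via desilylated hydroxy ester 11 (not isolated)
Conditions: aq. HF, MeCN, 0 °C → rt; then TsOH·H2O (cat.), PhMe, 80 °C
Reagents that add atoms: none
Why: Acidic fluoride desilylation gives hydroxy ester 11, which should close by acid-catalysed 6-exo-trig transesterification to the dihydroisocoumarin; only the acyl C–O bond changes, so both stereocentres keep their configuration.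

Step 8
Reactants: 12 (3S,4R)-6,8-dihydroxy-3,4,5,7-tetramethyl-3,4-dihydro-1H-isochromen-1-one
Product: 13 (3S,4R)-3,4,5,7-tetramethyl-3,4-dihydro-1H-isochromene-1,6,8-triol
Conditions: i-Bu2AlH (3.5 equiv), CH2Cl2–THF, −78 °C; aq. KNaC4H4O6 (potassium sodium tartrate)
Reagents that add atoms: none
Why: Half-reduction of a lactone to a lactol with i-Bu2AlH: the two phenols are first converted into aluminium phenoxides (hence the excess), and the cyclic aluminium hemiacetal should be stable at −78 °C, holding the aldehyde oxidation level until work-up.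

Step 9
Reactants: 14 methyl (3R)-3-hydroxybutanoate
Product: 15 methyl (3R)-3-[(tert-butyldimethylsilyl)oxy]butanoate
Conditions: TBSCl, imidazole, DMF, rt
Reagents that add atoms: tert-butyldimethylsilyl chloride, CC(C)(C)[Si](C)(C)Cl
Why: Standard silylation of a secondary alcohol; the C3 centre (the later C2') is not involved.

Step 10
Reactants: 15 methyl (3R)-3-[(tert-butyldimethylsilyl)oxy]butanoate
Product: 16 (3R)-3-[(tert-butyldimethylsilyl)oxy]-N-methoxy-N-methylbutanamide
Conditions: MeNH(OMe)·HCl, i-PrMgCl, THF, −20 → 0 °C
Reagents that add atoms: N,O-dimethylhydroxylamine hydrochloride, CNOC.Cl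
Why: Weinreb amide formation from an ester with the magnesium amide, as in step 3; the conditions are not basic enough to eliminate the β-silyloxy group.

Step 11
Reactants: 17 methyl 3-oxobutanoate (methyl acetoacetate); 16 (3R)-3-[(tert-butyldimethylsilyl)oxy]-N-methoxy-N-methylbutanamide
Product: 18 methyl (7R)-7-[(tert-butyldimethylsilyl)oxy]-3,5-dioxooctanoate
Conditions: 17 (1.5 equiv), LiN(i-Pr)2 (2.1 equiv per 17), THF, −78 → 0 °C; then 16, −78 → 0 °C; aq. NH4Cl
Reagents that add atoms: none
Why: γ-Acylation of the acetoacetate dianion with a Weinreb amide, as in step 4; the chelated adduct stops at the ketone level and the remote carbinol centre is untouched.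

Step 12
Reactants: 18 methyl (7R)-7-[(tert-butyldimethylsilyl)oxy]-3,5-dioxooctanoate
Product: 20 methyl 2-[(2R)-2-methyl-4-oxo-3,4-dihydro-2H-pyran-6-yl]acetate, via hydroxy diketo ester 19 (not isolated)
Conditions: aq. HF, MeCN, 0 °C → rt; then TsOH·H2O (cat.), CH2Cl2, 4 Å MS, rt
Reagents that add atoms: none
Why: Cyclodehydration of a δ-hydroxy-β-diketone to a 2,3-dihydro-4H-pyran-4-one: the freed C7 hydroxyl of 19 adds to the C3 ketone (six-membered hemiketal) and acid-catalysed loss of water toward C4 gives the vinylogous ester; the C7–O bond is not broken, so the R configuration is kept.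

Step 13
Reactants: 13 (3S,4R)-3,4,5,7-tetramethyl-3,4-dihydro-1H-isochromene-1,6,8-triol; 20 methyl 2-[(2R)-2-methyl-4-oxo-3,4-dihydro-2H-pyran-6-yl]acetate
Product: 23 7-hydroxy-5-[(2R,3S)-3-hydroxybutan-2-yl]-6,8-dimethyl-3-[(2R)-2-methyl-4-oxo-3,4-dihydro-2H-pyran-6-yl]-2H-chromen-2-one, via hydroxy aldehyde 21 (not isolated), via Knoevenagel adduct 22 (not isolated)
Conditions: piperidine (0.2 equiv), AcOH (0.2 equiv), 4 Å MS, MeCN, 50 °C
Reagents that add atoms: none
Why: Knoevenagel condensation–lactonization (the classical coumarin synthesis from salicylaldehydes and activated acetic esters): the lactol supplies aldehyde 21, the methylene of 20 between the ester and the vinylogous ketone condenses to 22, and the C8a hydroxyl closes onto the ester with loss of methanol. The coumarin is the only irreversible outlet, so reversible addition of the side-chain hydroxyl to the alkylidene should drain into 23, and the catalytic, buffered amine should leave the pyranone and C2' intact.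

## Compound list

1 | ethyl (3S)-3-hydroxybutanoate | C[C@H](O)CC(=O)OCC | starting material
2 | ethyl (2S,3S)-3-hydroxy-2-methylbutanoate | CCOC(=O)[C@@H](C)[C@H](C)O | intermediate
3 | ethyl (2S,3S)-3-[(tert-butyldimethylsilyl)oxy]-2-methylbutanoate | CCOC(=O)[C@@H](C)[C@H](C)O[Si](C)(C)C(C)(C)C | intermediate
4 | (2S,3S)-3-[(tert-butyldimethylsilyl)oxy]-N-methoxy-N,2-dimethylbutanamide | CON(C)C(=O)[C@@H](C)[C@H](C)O[Si](C)(C)C(C)(C)C | intermediate
5 | methyl 3-oxopentanoate | CCC(=O)CC(=O)OC | starting material
6 | N-methoxy-N-methylpropanamide | CCC(=O)N(C)OC | starting material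
7 | methyl 4-methyl-3,5-dioxoheptanoate (C4 unassigned) | CCC(=O)C(C)C(=O)CC(=O)OC | intermediate
8 | methyl (8S,9S)-9-[(tert-butyldimethylsilyl)oxy]-4,6,8-trimethyl-3,5,7-trioxodecanoate (C4, C6 unassigned) | COC(=O)CC(=O)C(C)C(=O)C(C)C(=O)[C@@H](C)[C@H](C)O[Si](C)(C)C(C)(C)C | intermediate
9 | methyl 2-[(2S,3S)-3-[(tert-butyldimethylsilyl)oxy]butan-2-yl]-2-hydroxy-3,5-dimethyl-4,6-dioxocyclohexane-1-carboxylate (ring centres unassigned; formed in the flask, not isolated) | COC(=O)C1C(=O)C(C)C(=O)C(C)C1(O)[C@@H](C)[C@H](C)O[Si](C)(C)C(C)(C)C | intermediate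
10 | methyl 2,4-dihydroxy-3,5-dimethyl-6-[(2R,3S)-3-[(tert-butyldimethylsilyl)oxy]butan-2-yl]benzoate | COC(=O)c1c(O)c(C)c(O)c(C)c1[C@@H](C)[C@H](C)O[Si](C)(C)C(C)(C)C | intermediate
11 | methyl 2,4-dihydroxy-6-[(2R,3S)-3-hydroxybutan-2-yl]-3,5-dimethylbenzoate (formed in the flask, not isolated) | COC(=O)c1c(O)c(C)c(O)c(C)c1[C@@H](C)[C@H](C)O | intermediate
12 | (3S,4R)-6,8-dihydroxy-3,4,5,7-tetramethyl-3,4-dihydro-1H-isochromen-1-one | O=C1c2c(O)c(C)c(O)c(C)c2[C@@H](C)[C@H](C)O1 | intermediate
13 | (3S,4R)-3,4,5,7-tetramethyl-3,4-dihydro-1H-isochromene-1,6,8-triol (C1 anomers) | OC1c2c(O)c(C)c(O)c(C)c2[C@@H](C)[C@H](C)O1 | intermediate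
14 | methyl (3R)-3-hydroxybutanoate | COC(=O)C[C@@H](C)O | starting material
15 | methyl (3R)-3-[(tert-butyldimethylsilyl)oxy]butanoate | COC(=O)C[C@@H](C)O[Si](C)(C)C(C)(C)C | intermediate
16 | (3R)-3-[(tert-butyldimethylsilyl)oxy]-N-methoxy-N-methylbutanamide | CON(C)C(=O)C[C@@H](C)O[Si](C)(C)C(C)(C)C | intermediate
17 | methyl 3-oxobutanoate (methyl acetoacetate) | CC(=O)CC(=O)OC | starting material
18 | methyl (7R)-7-[(tert-butyldimethylsilyl)oxy]-3,5-dioxooctanoate | COC(=O)CC(=O)CC(=O)C[C@@H](C)O[Si](C)(C)C(C)(C)C | intermediate
19 | methyl (7R)-7-hydroxy-3,5-dioxooctanoate (formed in the flask, not isolated) | COC(=O)CC(=O)CC(=O)C[C@@H](C)O | intermediate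
20 | methyl 2-[(2R)-2-methyl-4-oxo-3,4-dihydro-2H-pyran-6-yl]acetate | COC(=O)CC1=CC(=O)C[C@@H](C)O1 | intermediate
21 | 2,4-dihydroxy-6-[(2R,3S)-3-hydroxybutan-2-yl]-3,5-dimethylbenzaldehyde (open form of 13; formed in the flask, not isolated) | O=Cc1c(O)c(C)c(O)c(C)c1[C@@H](C)[C@H](C)O | intermediate
22 | methyl 3-{2,4-dihydroxy-6-[(2R,3S)-3-hydroxybutan-2-yl]-3,5-dimethylphenyl}-2-[(2R)-2-methyl-4-oxo-3,4-dihydro-2H-pyran-6-yl]prop-2-enoate (alkene geometry unassigned; formed in the flask, not isolated) | COC(=O)C(=Cc1c(O)c(C)c(O)c(C)c1[C@@H](C)[C@H](C)O)C1=CC(=O)C[C@@H](C)O1 | intermediate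
23 | 7-hydroxy-5-[(2R,3S)-3-hydroxybutan-2-yl]-6,8-dimethyl-3-[(2R)-2-methyl-4-oxo-3,4-dihydro-2H-pyran-6-yl]-2H-chromen-2-one | Cc1c(O)c(C)c2oc(=O)c(C3=CC(=O)C[C@@H](C)O3)cc2c1[C@@H](C)[C@H](C)O | target

## Step count and risks

Total step count: 13. Longest linear sequence: 8 steps (steps 1, 2, 3, 5, 6, 7, 8 and 13). Steps 4 and 9–12 are side branches.

**Step 6 (key step).** The C7 ketone is flanked by two methine carbons, so the aldol closure may be slow. O-cyclization of the C5 enol oxygen onto the ester, or methoxide cleavage of the non-enolized 2-methyl-1,3-diketone units, could then take over.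

Fallback: replace the ester by a dioxinone, in which Claisen closure and pyranone formation are structurally impossible. It sets out from amide 4 (with 6) and returns at lactone 12.
- The known 6-ethyl-2,2-dimethyl-4H-1,3-dioxin-4-one F1 (the ethyl homologue of the commercial acetone–diketene adduct) would be deprotonated with LiN(i-Pr)2 and propionylated at its γ-carbon with 6 to give 2,2-dimethyl-6-(3-oxopentan-2-yl)-4H-1,3-dioxin-4-one F2.
- The dianion of F2 would be acylated at its terminal carbon with 4 to give 6-[(6S,7S)-7-[(tert-butyldimethylsilyl)oxy]-4,6-dimethyl-3,5-dioxooctan-2-yl]-2,2-dimethyl-4H-1,3-dioxin-4-one F3.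
- Et3N in CH2Cl2 would then bring about the same C4a–C5 aldol closure and aromatization to 7-hydroxy-2,2,6,8-tetramethyl-5-[(2R,3S)-3-[(tert-butyldimethylsilyl)oxy]butan-2-yl]-4H-1,3-benzodioxin-4-one F4.
- Aqueous HF followed by TsOH in warm toluene would remove the silyl group and let the side-chain hydroxyl open the dioxinone with loss of acetone, giving 12.

**Step 5.** Bond formation between the secondary terminal carbanion of the trianion and the α-branched amide 4 may be slow. Proton transfer from 4 to the polyanion would then compete, with loss of the C2 configuration or elimination of the silyloxy group.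

Fallback: use a more electrophilic aldehyde and adjust the oxidation level afterwards. It sets out from ester 3 and returns at 8.
- i-Bu2AlH at −78 °C would give (2S,3S)-3-[(tert-butyldimethylsilyl)oxy]-2-methylbutanal F5.
- The trianion of 7 would add to F5 at −78 °C to give methyl (8R,9S)-9-[(tert-butyldimethylsilyl)oxy]-7-hydroxy-4,6,8-trimethyl-3,5-dioxodecanoate F6 as a mixture at C7.
- Dess–Martin periodinane would oxidize F6 to 8.

**Step 8.** The ortho aluminium phenoxide may assist collapse of the tetrahedral intermediate, leading to over-reduction past the lactol stage. Alternatively the phenoxide-deactivated lactone may be reduced incompletely.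

Fallback: mask the phenols during the reduction. It sets out from 12 and returns at 13.
- TBSOTf and 2,6-lutidine would give (3S,4R)-6,8-bis[(tert-butyldimethylsilyl)oxy]-3,4,5,7-tetramethyl-3,4-dihydro-1H-isochromen-1-one F7.
- i-Bu2AlH at −78 °C would give (3S,4R)-6,8-bis[(tert-butyldimethylsilyl)oxy]-3,4,5,7-tetramethyl-3,4-dihydro-1H-isochromen-1-ol F8.
- Bu4NF buffered with AcOH would remove both aryl silyl ethers to give 13.

**Step 13.** Three things may go wrong:
- the side-chain hydroxyl may trap the condensation product as a 1-substituted isochroman that does not reopen;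
- piperidine may add to C6' of the pyranone;
- C2' may be lost by retro-oxa-Michael opening under prolonged heating.

Fallback: keep the side-chain hydroxyl silylated during the condensation. It sets out from resorcylate 10 and returns at target 23.
- LiAlH4 in THF at 0 °C would give 4-(hydroxymethyl)-2,6-dimethyl-5-[(2R,3S)-3-[(tert-butyldimethylsilyl)oxy]butan-2-yl]benzene-1,3-diol F9, to be used crude.
- MnO2 in CH2Cl2 would oxidize the benzylic alcohol to 2,4-dihydroxy-3,5-dimethyl-6-[(2R,3S)-3-[(tert-butyldimethylsilyl)oxy]butan-2-yl]benzaldehyde F10.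
- Condensation of F10 with 20 under the conditions of step 13 can only end in the coumarin, 7-hydroxy-6,8-dimethyl-3-[(2R)-2-methyl-4-oxo-3,4-dihydro-2H-pyran-6-yl]-5-[(2R,3S)-3-[(tert-butyldimethylsilyl)oxy]butan-2-yl]-2H-chromen-2-one F11 (the same compound as A5).
- HF·pyridine in THF would then free the carbinol to give 23.

## Further compounds

F1 | step 6 | 6-ethyl-2,2-dimethyl-4H-1,3-dioxin-4-one | CCC1=CC(=O)OC(C)(C)O1
F2 | step 6 | 2,2-dimethyl-6-(3-oxopentan-2-yl)-4H-1,3-dioxin-4-one | CCC(=O)C(C)C1=CC(=O)OC(C)(C)O1
F3 | step 6 | 6-[(6S,7S)-7-[(tert-butyldimethylsilyl)oxy]-4,6-dimethyl-3,5-dioxooctan-2-yl]-2,2-dimethyl-4H-1,3-dioxin-4-one | CC(C(=O)C(C)C(=O)[C@@H](C)[C@H](C)O[Si](C)(C)C(C)(C)C)C1=CC(=O)OC(C)(C)O1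
F4 | step 6 | 7-hydroxy-2,2,6,8-tetramethyl-5-[(2R,3S)-3-[(tert-butyldimethylsilyl)oxy]butan-2-yl]-4H-1,3-benzodioxin-4-one | CC1(C)OC(=O)c2c(O1)c(C)c(O)c(C)c2[C@@H](C)[C@H](C)O[Si](C)(C)C(C)(C)C
F5 | step 5 | (2S,3S)-3-[(tert-butyldimethylsilyl)oxy]-2-methylbutanal | O=C[C@@H](C)[C@H](C)O[Si](C)(C)C(C)(C)C
F6 | step 5 | methyl (8R,9S)-9-[(tert-butyldimethylsilyl)oxy]-7-hydroxy-4,6,8-trimethyl-3,5-dioxodecanoate | COC(=O)CC(=O)C(C)C(=O)C(C)C(O)[C@@H](C)[C@H](C)O[Si](C)(C)C(C)(C)C
F7 | step 8 | (3S,4R)-6,8-bis[(tert-butyldimethylsilyl)oxy]-3,4,5,7-tetramethyl-3,4-dihydro-1H-isochromen-1-one | O=C1c2c(O[Si](C)(C)C(C)(C)C)c(C)c(O[Si](C)(C)C(C)(C)C)c(C)c2[C@@H](C)[C@H](C)O1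
F8 | step 8 | (3S,4R)-6,8-bis[(tert-butyldimethylsilyl)oxy]-3,4,5,7-tetramethyl-3,4-dihydro-1H-isochromen-1-ol | OC1c2c(O[Si](C)(C)C(C)(C)C)c(C)c(O[Si](C)(C)C(C)(C)C)c(C)c2[C@@H](C)[C@H](C)O1
F9 | step 13 | 4-(hydroxymethyl)-2,6-dimethyl-5-[(2R,3S)-3-[(tert-butyldimethylsilyl)oxy]butan-2-yl]benzene-1,3-diol | OCc1c(O)c(C)c(O)c(C)c1[C@@H](C)[C@H](C)O[Si](C)(C)C(C)(C)C
F10 | step 13 | 2,4-dihydroxy-3,5-dimethyl-6-[(2R,3S)-3-[(tert-butyldimethylsilyl)oxy]butan-2-yl]benzaldehyde | O=Cc1c(O)c(C)c(O)c(C)c1[C@@H](C)[C@H](C)O[Si](C)(C)C(C)(C)C
F11 | step 13 | 7-hydroxy-6,8-dimethyl-3-[(2R)-2-methyl-4-oxo-3,4-dihydro-2H-pyran-6-yl]-5-[(2R,3S)-3-[(tert-butyldimethylsilyl)oxy]butan-2-yl]-2H-chromen-2-one | Cc1c(O)c(C)c2oc(=O)c(C3=CC(=O)C[C@@H](C)O3)cc2c1[C@@H](C)[C@H](C)O[Si](C)(C)C(C)(C)C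
A1 | alternative 1 | 7-(methoxymethoxy)-6,8-dimethyl-3-[(2R)-2-methyl-4-oxo-3,4-dihydro-2H-pyran-6-yl]-5-[(2R,3S)-3-[(tert-butyldimethylsilyl)oxy]butan-2-yl]-2H-chromen-2-one | Cc1c(OCOC)c(C)c2oc(=O)c(C3=CC(=O)C[C@@H](C)O3)cc2c1[C@@H](C)[C@H](C)O[Si](C)(C)C(C)(C)C
A2 | alternative 1 | (2R)-6-[(E)-2-{2-hydroxy-4-(methoxymethoxy)-3,5-dimethyl-6-[(2R,3S)-3-[(tert-butyldimethylsilyl)oxy]butan-2-yl]phenyl}ethenyl]-2-methyl-2,3-dihydro-4H-pyran-4-one | Cc1c(OCOC)c(C)c(O)c(/C=C/C2=CC(=O)C[C@@H](C)O2)c1[C@@H](C)[C@H](C)O[Si](C)(C)C(C)(C)C
A3 | alternative 1 | carbon monoxide | [C-]#[O+]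
A4 | alternative 1 | palladium diacetate | CC(=O)[O-].CC(=O)[O-].[Pd+2]
A5 | alternative 2 | 7-hydroxy-6,8-dimethyl-3-[(2R)-2-methyl-4-oxo-3,4-dihydro-2H-pyran-6-yl]-5-[(2R,3S)-3-[(tert-butyldimethylsilyl)oxy]butan-2-yl]-2H-chromen-2-one | Cc1c(O)c(C)c2oc(=O)c(C3=CC(=O)C[C@@H](C)O3)cc2c1[C@@H](C)[C@H](C)O[Si](C)(C)C(C)(C)C
A6 | alternative 2 | 3-hydroxy-2,4-dimethyl-5-[(2R,3S)-3-[(tert-butyldimethylsilyl)oxy]butan-2-yl]phenyl 3-ethoxy-2-[(2R)-2-methyl-4-oxo-3,4-dihydro-2H-pyran-6-yl]prop-2-enoate | CCOC=C(C(=O)Oc1cc([C@@H](C)[C@H](C)O[Si](C)(C)C(C)(C)C)c(C)c(O)c1C)C1=CC(=O)C[C@@H](C)O1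
A7 | alternative 3 | 7-[(tert-butyldimethylsilyl)oxy]-5-[(2R,3S)-3-[(tert-butyldimethylsilyl)oxy]butan-2-yl]-6,8-dimethyl-3-[(2R)-2-methyl-4-oxo-3,4-dihydro-2H-pyran-6-yl]-2H-chromen-2-one | Cc1c(O[Si](C)(C)C(C)(C)C)c(C)c2oc(=O)c(C3=CC(=O)C[C@@H](C)O3)cc2c1[C@@H](C)[C@H](C)O[Si](C)(C)C(C)(C)C
A8 | alternative 3 | 7-[(tert-butyldimethylsilyl)oxy]-5-[(2R,3S)-3-[(tert-butyldimethylsilyl)oxy]butan-2-yl]-3-[1-methoxy-3-(trimethylsilyloxy)buta-1,3-dien-1-yl]-6,8-dimethyl-2H-chromen-2-one | Cc1c(O[Si](C)(C)C(C)(C)C)c(C)c2oc(=O)c(C(OC)=CC(=C)O[Si](C)(C)C)cc2c1[C@@H](C)[C@H](C)O[Si](C)(C)C(C)(C)C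
A9 | alternative 3 | acetaldehyde | CC=O
A10 | alternative 3 | titanium tetraisopropoxide | CC(C)O[Ti](OC(C)C)(OC(C)C)OC(C)C
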